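**Target:** 5-hydroxy-7-methoxy-3,6,8-tris(3-methylbut-2-enyl)-2-(2,4,5-trihydroxyphenyl)chromen-4-one (28), an achiral triprenylated flavone.

## The problem

The target is a flavone: ring A is fused to the 4-pyranone ring C along C4a–C8a, and ring B is attached to C2 by a single aryl–heteroaryl bond. It has no stereocentre, so nothing has to be controlled or relayed in space and the whole difficulty is regiochemical. Ring A is hexasubstituted (C4a, O5, prenyl at C6, O7, prenyl at C8, O8a) and only O7 is methylated, so it must be told apart from O5 and from the three hydroxyls of ring B. Putting two prenyl groups on a phloroglucinol by electrophilic substitution and then methylating the oxygen between them is unselective (O- against C-alkylation, wrong carbon, over-alkylation). A third prenyl group sits at C3 of ring C beside the aryl group, a position that classical flavone syntheses leave unsubstituted. The prenyl groups do not survive strong Brønsted or Lewis acids (chroman formation with a neighbouring hydroxyl, hydration), electrophilic halogen, oxidants or hydrogenation, and the free 2,4,5-trihydroxyphenyl ring B is a hydroxyquinol that air oxidises to a quinone, above all in base. The feature that opens a short route is the strict alternation in ring A: oxygen at C5, C7 and C8a, carbon at C4a, C6 and C8. A 3-methoxycyclobutenone carrying both prenyl groups can supply C6, C7, C8 and C8a, and a siloxyalkyne can supply C4a and C5. Their thermal union delivers the three oxygens already differentiated as OSi, OMe and OH, with the one unsubstituted carbon, C4a, exactly where ring C must be attached.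

## Retrosynthesis

**28 from 27.** The last cut removes only the three methoxymethyl groups from O2', O4' and O5'. Ring B has to stay masked through organolithium chemistry and a copper-mediated oxidation, and must be unmasked without hydrogenolysis and without strong acid. Acetal protection meets this: it is inert to base, acetylides and acetate, and it is lost in dilute methanolic acid below the acidity that protonates a trisubstituted alkene. Benzyl ethers (hydrogenolysis would reduce the prenyl groups) and methyl ethers (indistinguishable from the O7 methyl) are excluded; silyl ethers are held in reserve. O5 needs no protection because it is hydrogen-bonded to the C4 carbonyl.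

**27 from 21 and 26.** Ring C is cut at O1–C2 and C3–C4, giving salicylaldehyde 21 and the aryl prenyl alkyne 26. The forward reaction is the rhodium-catalysed oxidative annulation in which the formyl C–H bond adds across the alkyne and the phenol oxygen closes the ring. This cut is preferred to a Baker–Venkataraman sequence, which closes ring C by acid-catalysed dehydration and still needs a separate C3 prenylation. It is also preferred to a C2–C1' cross-coupling, which needs the fully substituted chromone first. One step brings in C2, C3, ring B and the third prenyl group without acid. Aldehyde 21 is C2v-symmetric, so either hydroxyl gives the same chromone and the other becomes 5-OH. The forward step must insert 26 with its aryl carbon next to oxygen and leave the 1,4-enyne and the free phenol intact.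

**21 from 20 from 18.** Removing the silyl group (20) and then the formyl carbon, the future C4 (18), leaves a pentasubstituted phenol whose only ring hydrogen is at the future C4a, between a free hydroxyl and a siloxy group. Magnesium-mediated formylation is specific for the position ortho to a free phenol and runs under amine base, whereas the classical electrophilic formylations generate acid beside two ortho-prenylphenol units. One free hydroxyl and one silyl ether, as in 18, is what this method needs: a single magnesium phenoxide.

**18 from 8 and 13 (key disconnection).** Ring A is cut at C4a–C8a and C5–C6 (flavone numbering) into racemic cyclobutenone 8 and siloxyalkyne 13, the retron of a Danheiser benzannulation. The neighbouring option, C-prenylation of a preformed trioxygenated benzene followed by selective O-methylation and O-silylation, has to solve three regiochemical problems by reagent control. Here the connectivity of the partners fixes every substituent: the methoxy group is flanked by both prenyl groups from the start, and the other two oxygens emerge as OH and OSi. A C26 hexasubstituted benzene is reduced to a C15 cyclobutenone and a C2 alkyne, each one or two steps from purchasable material. The forward reaction needs one regiochemical outcome, the orientation of the ketene–alkyne cycloaddition, and it needs ring opening of a vinylogous ester at a temperature the siloxyalkyne tolerates.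

**8 from 4 and 6; 4 from 1 and 2; 6 from 5.** The four-membered ring is cut at C1–C2 and C3–C4 into ynol ether 4 and prenylketene 7, the latter generated from acid chloride 6. A ketene–ynol ether [2+2] cycloaddition is regiospecific by the same polarisation argument as the key step and builds the cyclobutenone with all four substituents in one step. Ynol ether 4 is cut at the propargylic C–C bond into lithium methoxyacetylide 3 (from chloroacetal 1) and prenyl bromide 2; acid chloride 6 comes from acid 5.

**13 from 9 and 10.** The siloxyalkyne is cut at O–Si and C–O: lithium ethynolate 12, obtained by oxidation of lithium acetylide 11 from acetylene 9, is silylated on oxygen by silyl triflate 10. The triisopropylsilyl group is chosen because it slows the 1,3-shift of silicon from oxygen to carbon that destroys smaller silyl ynol ethers.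

**26 from 24 and 2; 24 from 23 from 22.** The 1,4-enyne is cut at the propargylic C–C bond into acetylide 25 (from terminal alkyne 24) and prenyl bromide 2, the same alkylation used for 4. Alkyne 24 is the one-carbon homologue of aldehyde 23, the tris-acetal of purchasable 2,4,5-trihydroxybenzaldehyde 22, in which the ring B oxygenation pattern is bought.

## Roads not taken

**Alternative 1:** lactone tether from O2' to C3.
- **Cut:** the C2–C1' bond, made intramolecular by esterifying a chromone-3-acetic acid with a bromophenol to give aryl ester A1.
- **Forward key step:** zerovalent palladium (from Pd(OAc)2, a phosphine and a carbonate or pivalate base) inserts into the C–Br bond, the aryl palladium species metalates the free C2–H of the chromone, and reductive elimination forms C2–C1' and closes the seven-membered lactone A2. Half-reduction of the lactone carbonyl and isopropylidene Wittig olefination would then turn the two-carbon bridge into the C3 prenyl group and free O2'.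
- **Merits:** the site of arylation is fixed by the tether, one handle accounts for both the 2'-oxygen and the C3 side chain, and the third prenyl group is built late.
- **Weak points:**
  - It says nothing about ring A; the 6,8-diprenyl-7-methoxy pattern of A1 must still be won by classical substitution.
  - C2 is the electrophilic β-carbon of the enone and C3 carries no hydrogen, so a Heck pathway is closed and the step depends on concerted metalation–deprotonation through a medium-ring palladacycle.
  - An aryl ester with a doubly activated α-methylene group in hot carbonate base is prone to acyl transfer.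
  - The half-reduction must spare the chromone carbonyl.
- **Comparison:** in regiochemical certainty at C2 and C3 this road is better, since connectivity guarantees what step 11 of the chosen plan leaves to the electronic bias of alkyne insertion. The chosen plan sets against this that one annulation replaces four operations and that ring A, the harder ring, is actually solved.

**Alternative 2:** triple cross-metathesis.
- **Cut:** the three CH=C(CH3)2 double bonds, leading back to the 3,6,8-triallylflavone A3.
- **Forward key step:** A3 and excess 2-methylbut-2-ene with the second-generation Grubbs catalyst give the triprenyl compound A4 with loss of propene. A4 is constitutionally identical with compound 27 of the chosen route.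
- **Merits:** this is probably the most reliable of the three. Allyl groups go in by O-allylation and Claisen rearrangement with dependable ortho selectivity, they tolerate the acid of a classical flavone cyclodehydration, and the prenyl groups exist for only two steps.
- **Weak points:**
  - Three metatheses must all go to completion on one molecule, or mixtures of partly exchanged products result.
  - Ruthenium hydrides can isomerise an ortho-allylphenol to the propenyl compound.
  - The ring A sequence (two Claisen rearrangements, then methylation of O7 but not O5) and the C3 allylation add up to a long linear route.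
- **Comparison:** this road is clearly gentler on the prenyl groups, which the chosen plan carries through seven steps. The chosen plan sets against this that every one of those steps except the last is neutral or basic, that ring A regiochemistry is fixed by connectivity instead of by a sequence of rearrangements and a chelation-controlled methylation, and that the route is much shorter. The final deprotection risk is the same in both.

**Alternative 3:** Dötz benzannulation for ring B.
- **Cut:** ring B at C5'–C6', C1'–C2' and C2'–C3', leading back to the 2-ethynylchromone A5 and the Fischer carbene complex A6 of zerovalent chromium, (CO)5Cr=C(OMe)C(OEt)=CH2.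
- **Forward key step:** alkyne insertion into the carbene, CO insertion and electrocyclisation give the 2-aryl chromone A7, with the new phenol oxygen at C2' next to the chromone.
- **Merits:** ring B is built regioselectively on a finished chromone, and the 2'-hydroxyl arrives free and distinct.
- **Weak points:**
  - In A7 the oxygens at C4' and C5' are ethyl and methyl ethers, which cannot be cleaved in the presence of the O7 methyl ether and three prenyl groups.
  - A5 is an electron-poor, ynone-like alkyne, a poor partner for the benzannulation.
  - Stoichiometric chromium is used late in the synthesis.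
  - A5 already contains the whole of ring A with three prenyl groups, made by other means.
- **Comparison:** the strategy spends its key step on ring B, which can be bought with the correct oxygenation as aldehyde 22, and leaves the difficult ring untouched. It is better only in that the C2–C1' bond and the 2'-hydroxyl are unambiguous. The chosen plan sets against this that its own benzannulation is spent on ring A and that all its protecting groups are removable.

Key step: step 5

Remark on the chemistry: the target is achiral; the only stereocentres met on the way (in 8, 15 and 17) are racemic and disappear on aromatisation, so no step has to control configuration.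

## Route

Step 1
Reactants: 1 chloroacetaldehyde dimethyl acetal (2-chloro-1,1-dimethoxyethane); 2 prenyl bromide (1-bromo-3-methylbut-2-ene)
Product: 4 1-methoxy-5-methylhex-4-en-1-yne, via lithium methoxyacetylide 3 (not isolated)
Conditions: LiNEt2 (3.1 equiv), THF, 0 °C; then 2, DMPU, −78 °C → rt
Reagents that add atoms: none
Why: Three equivalents of amide base eliminate methanol and HCl from the chloroacetal and deprotonate the resulting methoxyethyne, the standard one-flask entry to lithium alkoxyacetylides; the acetylide then displaces bromide at the primary allylic carbon of 2 (SN2 alkylation promoted by DMPU), so the volatile, hazardous methoxyethyne is never handled.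

Step 2
Reactants: 5 5-methylhex-4-enoic acid
Product: 6 5-methylhex-4-enoyl chloride
Conditions: (COCl)2, DMF (cat.), CH2Cl2, 0 °C → rt; used crude
Reagents that add atoms: oxalyl chloride, O=C(Cl)C(=O)Cl
Why: Acid chloride formation through the Vilsmeier-type chloroiminium salt is fast at 0 °C and evolves only gases, so the trisubstituted alkene is not exposed to HCl for long; the crude chloride is used at once.

Step 3
Reactants: 6 5-methylhex-4-enoyl chloride; 4 1-methoxy-5-methylhex-4-en-1-yne
Product: 8 racemic 3-methoxy-2,4-bis(3-methylbut-2-enyl)cyclobut-2-en-1-one, via prenylketene 7 (not isolated)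
Conditions: Et3N, CH2Cl2, rt → 40 °C, slow addition of 6 to 4 and Et3N
Reagents that add atoms: none
Why: Dehydrochlorination gives aldoketene 7, which the electron-rich ynol ether 4 traps in a thermal ketene–alkyne [2+2] cycloaddition; the alkyne carbon β to oxygen (the prenyl-bearing one) bonds to the ketene carbonyl carbon, which fixes the 3-methoxy-2,4-dialkyl pattern, and slow addition keeps the ketene concentration low against dimerisation. The C4 stereocentre forms as a racemate and is lost in step 5.

Step 4
Reactants: 9 acetylene (ethyne); 10 triisopropylsilyl trifluoromethanesulfonate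
Product: 13 triisopropyl(ethynyloxy)silane (triisopropylsiloxyethyne), via lithium acetylide 11 (not isolated), via lithium ethynolate 12 (not isolated)
Conditions: n-BuLi, THF, −78 °C (9 in excess); t-BuOOH/LiN(SiMe3)2 (premixed, THF, −78 °C), −78 → 0 °C; then 10, −78 → 0 °C
Reagents that add atoms: tert-butyl hydroperoxide, CC(C)(C)OO
Why: The acetylide carbon attacks the electrophilic peroxide oxygen of t-BuOOLi to give the ynolate (the established oxidation of lithium acetylides to ynolates, applied here to the parent acetylide), and the hard, bulky silyl triflate silylates the ynolate on oxygen; the triisopropylsilyl group is chosen because it resists the 1,3-shift to a silylketene.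

Step 5
Reactants: 8 racemic 3-methoxy-2,4-bis(3-methylbut-2-enyl)cyclobut-2-en-1-one; 13 triisopropyl(ethynyloxy)silane
Product: 18 3-methoxy-2,4-bis(3-methylbut-2-enyl)-5-(triisopropylsilyloxy)phenol, via vinylketene 14 (not isolated), via 4-vinylcyclobutenone 15 (not isolated), via dienylketene 16 (not isolated), via cyclohexadienone 17 (not isolated)
Conditions: 13 (2 equiv), toluene, 110 °C, sealed tube, argon
Reagents that add atoms: none
Why: Heating opens 8 by conrotatory 4π electrocyclic cleavage of the C1–C4 bond, the C4 prenyl group rotating outward, to give vinylketene 14. Siloxyalkyne 13 is polarised by oxygen so that its CH carbon is the nucleophile; it attacks the ketene carbonyl carbon, and [2+2] cycloaddition across the ketene C=C gives 4-vinylcyclobutenone 15, forming the future C4a–C8a and C5–C6 bonds. A second, reversible 4π opening gives dienylketene 16, and the isomer with ketene and alkenyl group cis closes by thermal disrotatory 6π electrocyclisation between the ketene carbon and the terminal CH carbon (re-forming the C8–C8a bond broken at the start) to cyclohexadienone 17, which tautomerises to phenol 18; ring A is thus closed by a pericyclic six-electron closure, not by an ionic cyclisation. This is the Danheiser benzannulation, whose closest precedents are alkyl- and aryl-substituted cyclobutenones reacting with trialkylsiloxyalkynes; a 3-methoxy-2,4-dialkylcyclobutenone is a new member of that class. No stereocentre is set: those of 8, 15 and 17 are racemic and vanish on aromatisation. The selectivity needed is the orientation of the ketene–alkyne cycloaddition, and the polarisation of 13 secures it, placing the unsubstituted carbon between the OH- and OSi-bearing carbons and leaving the methoxy group flanked by both prenyl groups. The conditions are neutral, so the two prenyl alkenes meet no acid, and geometry keeps them from the ketenes: the C2 prenyl alkene is too close to reach the ketene and the outward-rotated C4 prenyl group points away from it. An excess of 13 keeps trapping faster than ketene dimerisation or acylation of the product phenol.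

Step 6
Reactants: 18 3-methoxy-2,4-bis(3-methylbut-2-enyl)-5-(triisopropylsilyloxy)phenol
Product: 20 2-hydroxy-4-methoxy-3,5-bis(3-methylbut-2-enyl)-6-(triisopropylsilyloxy)benzaldehyde, via hydroxymethylphenol 19 (not isolated)
Conditions: MgCl2, Et3N, (CH2O)n, MeCN, 80 °C
Reagents that add atoms: paraformaldehyde (as formaldehyde), C=O
Why: Casnati–Skattebøl ortho-formylation: the magnesium phenoxide of 18 delivers formaldehyde through a six-membered chelate to the ortho carbon, here the only unsubstituted ring position, and the benzylic alkoxide of 19 is oxidised by a second formaldehyde (Oppenauer-type hydride transfer, giving methanol). The medium is basic and free of electrophilic acid, so the prenyl groups and the silyl ether are not touched.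

Step 7
Reactants: 20 2-hydroxy-4-methoxy-3,5-bis(3-methylbut-2-enyl)-6-(triisopropylsilyloxy)benzaldehyde
Product: 21 2,6-dihydroxy-4-methoxy-3,5-bis(3-methylbut-2-enyl)benzaldehyde
Conditions: Bu4NF, AcOH, THF, 0 °C
Reagents that add atoms: none
Why: Fluoride cleaves the aryl silyl ether, which is activated by the ortho formyl group; acetic acid buffers the phenoxide so the electron-rich dihydroxybenzaldehyde is not left in base, and the product is C2v-symmetric.

Step 8
Reactants: 22 2,4,5-trihydroxybenzaldehyde
Product: 23 2,4,5-tris(methoxymethoxy)benzaldehyde
Conditions: MOMCl (excess), i-Pr2NEt, CH2Cl2, 0 °C → rt, argon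
Reagents that add atoms: chloromethyl methyl ether, COCCl
Why: O-Alkylation of the three phenols by the reactive chloromethyl ether under amine base (acetal protection); an excess and longer time serve the hydrogen-bonded 2-OH, and exclusion of air protects the hydroxyquinol until it is capped.

Step 9
Reactants: 23 2,4,5-tris(methoxymethoxy)benzaldehyde
Product: 24 1-ethynyl-2,4,5-tris(methoxymethoxy)benzene
Conditions: dimethyl (1-diazo-2-oxopropyl)phosphonate, K2CO3, MeOH, rt
Reagents that add atoms: dimethyl (1-diazo-2-oxopropyl)phosphonate, COP(=O)(OC)C(=[N+]=[N-])C(C)=O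
Why: Ohira–Bestmann variant of the Seyferth–Gilbert homologation: the diazophosphonate anion released by methanolysis adds to the non-enolisable aldehyde, and loss of dimethyl phosphate and N2 with 1,2-hydrogen shift gives the terminal alkyne under conditions to which the acetals are inert.

Step 10
Reactants: 24 1-ethynyl-2,4,5-tris(methoxymethoxy)benzene; 2 prenyl bromide
Product: 26 1,2,4-tris(methoxymethoxy)-5-(5-methylhex-4-en-1-ynyl)benzene, via lithium arylacetylide 25 (not isolated)
Conditions: n-BuLi, THF, −78 °C; then 2, DMPU, −78 °C → rt
Reagents that add atoms: none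
Why: The terminal alkyne is by far the most acidic site, so one equivalent of n-BuLi at −78 °C gives acetylide 25 without ortho-metalation; SN2 alkylation at the primary carbon of 2 gives the 1,4-enyne, the same reaction type as in step 1.

Step 11
Reactants: 21 2,6-dihydroxy-4-methoxy-3,5-bis(3-methylbut-2-enyl)benzaldehyde; 26 1,2,4-tris(methoxymethoxy)-5-(5-methylhex-4-en-1-ynyl)benzene
Product: 27 5-hydroxy-7-methoxy-3,6,8-tris(3-methylbut-2-enyl)-2-[2,4,5-tris(methoxymethoxy)phenyl]chromen-4-one
Conditions: [RhCl(cod)]2 (cat.), C5H2Ph4 (1,2,3,4-tetraphenylcyclopentadiene, cat.), Cu(OAc)2·H2O (2 equiv), o-xylene, 120 °C, N2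
Reagents that add atoms: none
Why: Rhodium-catalysed oxidative annulation of a salicylaldehyde with an internal alkyne: the phenoxide binds trivalent rhodium, the formyl C–H bond is cleaved to a five-membered acyl rhodacycle, the alkyne inserts with the acyl group going to the alkyl-bearing carbon and rhodium to the aryl-bearing carbon, and C–O reductive elimination closes ring C with ring B at C2 and the prenyl group at C3; Cu(OAc)2 returns monovalent rhodium to the trivalent state. Because 21 is symmetric either hydroxyl gives the same chromone, and the second one remains as the chelated 5-OH.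

Step 12
Reactants: 27 5-hydroxy-7-methoxy-3,6,8-tris(3-methylbut-2-enyl)-2-[2,4,5-tris(methoxymethoxy)phenyl]chromen-4-one
Product: 28 5-hydroxy-7-methoxy-3,6,8-tris(3-methylbut-2-enyl)-2-(2,4,5-trihydroxyphenyl)chromen-4-one
Conditions: 3 M aq HCl, MeOH (degassed), 40 °C, argon
Reagents that add atoms: none
Why: Acid-catalysed methanolysis of the three aryl methoxymethyl acetals (transacetalisation to dimethoxymethane) runs through oxocarbenium ions at an acidity and temperature below those needed to protonate a trisubstituted alkene; 5-OH is tied up in a hydrogen bond to the C4 carbonyl, which disfavours chroman formation with the C6 prenyl group, and degassed solvent protects the freed hydroxyquinol.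

## Compound list

1 | chloroacetaldehyde dimethyl acetal (2-chloro-1,1-dimethoxyethane) | COC(CCl)OC | starting material
2 | prenyl bromide (1-bromo-3-methylbut-2-ene) | CC(C)=CCBr | starting material
3 | lithium methoxyacetylide | [Li]C#COC | intermediate
4 | 1-methoxy-5-methylhex-4-en-1-yne | COC#CCC=C(C)C | intermediate
5 | 5-methylhex-4-enoic acid | CC(C)=CCCC(=O)O | starting material
6 | 5-methylhex-4-enoyl chloride | CC(C)=CCCC(=O)Cl | intermediate
7 | prenylketene (5-methylhexa-1,4-dien-1-one) | CC(C)=CCC=C=O | intermediate
8 | racemic 3-methoxy-2,4-bis(3-methylbut-2-enyl)cyclobut-2-en-1-one | COC1=C(CC=C(C)C)C(=O)C1CC=C(C)C | intermediate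
9 | acetylene (ethyne) | C#C | starting material
10 | triisopropylsilyl trifluoromethanesulfonate | CC(C)[Si](C(C)C)(C(C)C)OS(=O)(=O)C(F)(F)F | starting material
11 | lithium acetylide | [Li]C#C | intermediate
12 | lithium ethynolate | [Li]OC#C | intermediate
13 | triisopropyl(ethynyloxy)silane (triisopropylsiloxyethyne) | C#CO[Si](C(C)C)(C(C)C)C(C)C | intermediate
14 | vinylketene, (3Z)-3-methoxy-7-methyl-2-(3-methylbut-2-enyl)octa-1,3,6-trien-1-one | O=C=C(CC=C(C)C)/C(OC)=C/CC=C(C)C | intermediate
15 | 4-vinylcyclobutenone, racemic 4-[(1Z)-1-methoxy-5-methylhexa-1,4-dienyl]-4-(3-methylbut-2-enyl)-3-(triisopropylsilyloxy)cyclobut-2-en-1-one | O=C1C=C(O[Si](C(C)C)(C(C)C)C(C)C)C1(CC=C(C)C)/C(OC)=C/CC=C(C)C | intermediate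
16 | dienylketene, (3E,5Z)-5-methoxy-9-methyl-4-(3-methylbut-2-enyl)-3-(triisopropylsilyloxy)deca-1,3,5,8-tetraen-1-one | O=C=C/C(O[Si](C(C)C)(C(C)C)C(C)C)=C(CC=C(C)C)\C(OC)=C\CC=C(C)C | intermediate
17 | cyclohexadienone, racemic 5-methoxy-4,6-bis(3-methylbut-2-enyl)-3-(triisopropylsilyloxy)cyclohexa-2,4-dien-1-one | O=C1C=C(O[Si](C(C)C)(C(C)C)C(C)C)C(CC=C(C)C)=C(OC)C1CC=C(C)C | intermediate
18 | 3-methoxy-2,4-bis(3-methylbut-2-enyl)-5-(triisopropylsilyloxy)phenol | Oc1cc(O[Si](C(C)C)(C(C)C)C(C)C)c(CC=C(C)C)c(OC)c1CC=C(C)C | intermediate
19 | hydroxymethylphenol, 2-(hydroxymethyl)-5-methoxy-4,6-bis(3-methylbut-2-enyl)-3-(triisopropylsilyloxy)phenol | OCc1c(O)c(CC=C(C)C)c(OC)c(CC=C(C)C)c1O[Si](C(C)C)(C(C)C)C(C)C | intermediate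
20 | 2-hydroxy-4-methoxy-3,5-bis(3-methylbut-2-enyl)-6-(triisopropylsilyloxy)benzaldehyde | O=Cc1c(O)c(CC=C(C)C)c(OC)c(CC=C(C)C)c1O[Si](C(C)C)(C(C)C)C(C)C | intermediate
21 | 2,6-dihydroxy-4-methoxy-3,5-bis(3-methylbut-2-enyl)benzaldehyde | O=Cc1c(O)c(CC=C(C)C)c(OC)c(CC=C(C)C)c1O | intermediate
22 | 2,4,5-trihydroxybenzaldehyde | O=Cc1cc(O)c(O)cc1O | starting material
23 | 2,4,5-tris(methoxymethoxy)benzaldehyde | O=Cc1cc(OCOC)c(OCOC)cc1OCOC | intermediate
24 | 1-ethynyl-2,4,5-tris(methoxymethoxy)benzene | C#Cc1cc(OCOC)c(OCOC)cc1OCOC | intermediate
25 | lithium arylacetylide, lithium 2-[2,4,5-tris(methoxymethoxy)phenyl]ethynide | [Li]C#Cc1cc(OCOC)c(OCOC)cc1OCOC | intermediate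
26 | 1,2,4-tris(methoxymethoxy)-5-(5-methylhex-4-en-1-ynyl)benzene | CC(C)=CCC#Cc1cc(OCOC)c(OCOC)cc1OCOC | intermediate
27 | 5-hydroxy-7-methoxy-3,6,8-tris(3-methylbut-2-enyl)-2-[2,4,5-tris(methoxymethoxy)phenyl]chromen-4-one | COc1c(CC=C(C)C)c(O)c2c(=O)c(CC=C(C)C)c(-c3cc(OCOC)c(OCOC)cc3OCOC)oc2c1CC=C(C)C | intermediate
28 | 5-hydroxy-7-methoxy-3,6,8-tris(3-methylbut-2-enyl)-2-(2,4,5-trihydroxyphenyl)chromen-4-one | COc1c(CC=C(C)C)c(O)c2c(=O)c(CC=C(C)C)c(-c3cc(O)c(O)cc3O)oc2c1CC=C(C)C | target

## Step count and risk

Total: 12 steps. Longest linear sequence: 7 steps (steps 1, 3, 5, 6, 7, 11, 12, from 1).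

**Step 5 (key step).** The methoxy group makes 8 a vinylogous ester, so ring opening may need a temperature at which 13 isomerises by 1,3-silyl shift to a silylketene. The alkyl-substituted vinylketene may also dimerise or acylate the product phenol faster than the alkyne traps it.
Fallback, setting out from 6, 10 and 4 and returning at 18: the roles of the partners are exchanged, so that the siloxy group is locked into the cyclobutenone and the robust ynol ether 4 is the ketenophile.
- Acid chloride 6 is converted (EtOH, pyridine) into ethyl 5-methylhex-4-enoate F1.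
- Kowalski ester homologation (LiCHBr2 from CH2Br2 and lithium 2,2,6,6-tetramethylpiperidide, then LiN(SiMe3)2 and n-BuLi) gives lithium 5-methylhex-4-en-1-yn-1-olate F2.
- O-Silylation of F2 with 10 gives triisopropyl(5-methylhex-4-en-1-ynyloxy)silane F3.
- [2+2] cycloaddition of F3 with ketene (CH2=C=O) gives 2-(3-methylbut-2-enyl)-3-(triisopropylsilyloxy)cyclobut-2-en-1-one F4.
- Heating F4 with 4 in toluene runs the same ring-opening, cycloaddition and electrocyclisation sequence and should give 18, because the prenyl-bearing carbon of 4 now attacks the ketene carbon.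

**Step 4.** Monolithium acetylide may disproportionate on warming before oxidation is complete, and the unhindered ynolate carbon may be silylated in competition with oxygen, which leads to the silylketene.
Fallback, setting out from 10 and returning at 13: the alkyne is made by elimination, not from an ynolate.
- Silylation of acetaldehyde with 10 (Et3N, CH2Cl2) gives triisopropyl(vinyloxy)silane F5.
- Bromine at −78 °C adds to give (1,2-dibromoethoxy)triisopropylsilane F6.
- Et3N in the same flask dehydrobrominates F6 to [(Z)-2-bromovinyloxy]triisopropylsilane F7 (mainly this isomer).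
- LiN(i-Pr)2 (2 equiv, THF, −78 °C) eliminates HBr, and protonation on work-up gives 13.

**Step 11.** The 1,4-enyne may isomerise to an allene or a conjugated enyne at 120 °C, the electron-rich phenol may be degraded oxidatively by divalent copper, and the ortho acetal group on the alkyne may erode the regioselectivity of insertion.
Fallback, setting out from 20 and 25 and returning at 27: ring C is built stepwise and the C3 prenyl group is added last.
- Addition of 25 (2.2 equiv, THF, −78 → 0 °C) to 20 gives racemic 2-[1-hydroxy-3-[2,4,5-tris(methoxymethoxy)phenyl]prop-2-ynyl]-5-methoxy-4,6-bis(3-methylbut-2-enyl)-3-(triisopropylsilyloxy)phenol F8.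
- MnO2 (CH2Cl2) oxidises it to 1-[2-hydroxy-4-methoxy-3,5-bis(3-methylbut-2-enyl)-6-(triisopropylsilyloxy)phenyl]-3-[2,4,5-tris(methoxymethoxy)phenyl]prop-2-yn-1-one F9.
- Amine-mediated 6-endo oxa-Michael cyclisation (Et2NH, EtOH) gives 7-methoxy-6,8-bis(3-methylbut-2-enyl)-5-(triisopropylsilyloxy)-2-[2,4,5-tris(methoxymethoxy)phenyl]chromen-4-one F10.
- C3 lithiation with LiN(i-Pr)2 (THF, −78 °C) and alkylation with 2 gives 7-methoxy-3,6,8-tris(3-methylbut-2-enyl)-5-(triisopropylsilyloxy)-2-[2,4,5-tris(methoxymethoxy)phenyl]chromen-4-one F11.
- Bu4NF/AcOH removes the silyl group and gives 27.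

**Step 12.** A prenyl group may cyclise under acid onto a neighbouring hydroxyl (C6 prenyl with 5-OH, C3 prenyl with 2'-OH), an alkene may be hydrated, and the liberated hydroxyquinol may be oxidised by air.
Fallback, setting out from 22 (with 2 and 21) and returning at 28: ring B is carried as silyl ethers, so the last step uses fluoride in place of acid.
- TBSCl and imidazole (DMF) convert 22 into 2,4,5-tris(tert-butyldimethylsilyloxy)benzaldehyde F12.
- Corey–Fuchs olefination (CBr4, PPh3) gives 1-(2,2-dibromoethenyl)-2,4,5-tris(tert-butyldimethylsilyloxy)benzene F13.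
- n-BuLi (2 equiv), then 2 and DMPU, gives 1,2,4-tris(tert-butyldimethylsilyloxy)-5-(5-methylhex-4-en-1-ynyl)benzene F14.
- Annulation with 21 as in step 11 gives 5-hydroxy-7-methoxy-3,6,8-tris(3-methylbut-2-enyl)-2-[2,4,5-tris(tert-butyldimethylsilyloxy)phenyl]chromen-4-one F15.
- Bu4NF buffered with AcOH (THF, 0 °C, degassed) gives 28.

## Further compounds

F1 | step 5 | ethyl 5-methylhex-4-enoate | CCOC(=O)CCC=C(C)C
F2 | step 5 | lithium 5-methylhex-4-en-1-yn-1-olate | [Li]OC#CCC=C(C)C
F3 | step 5 | triisopropyl(5-methylhex-4-en-1-ynyloxy)silane | CC(C)=CCC#CO[Si](C(C)C)(C(C)C)C(C)C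
F4 | step 5 | 2-(3-methylbut-2-enyl)-3-(triisopropylsilyloxy)cyclobut-2-en-1-one | O=C1CC(O[Si](C(C)C)(C(C)C)C(C)C)=C1CC=C(C)C
F5 | step 4 | triisopropyl(vinyloxy)silane | C=CO[Si](C(C)C)(C(C)C)C(C)C
F6 | step 4 | racemic (1,2-dibromoethoxy)triisopropylsilane | BrCC(Br)O[Si](C(C)C)(C(C)C)C(C)C
F7 | step 4 | [(Z)-2-bromovinyloxy]triisopropylsilane | Br/C=C\O[Si](C(C)C)(C(C)C)C(C)C
F8 | step 11 | racemic 2-[1-hydroxy-3-[2,4,5-tris(methoxymethoxy)phenyl]prop-2-ynyl]-5-methoxy-4,6-bis(3-methylbut-2-enyl)-3-(triisopropylsilyloxy)phenol | OC(C#Cc1cc(OCOC)c(OCOC)cc1OCOC)c1c(O)c(CC=C(C)C)c(OC)c(CC=C(C)C)c1O[Si](C(C)C)(C(C)C)C(C)C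
F9 | step 11 | 1-[2-hydroxy-4-methoxy-3,5-bis(3-methylbut-2-enyl)-6-(triisopropylsilyloxy)phenyl]-3-[2,4,5-tris(methoxymethoxy)phenyl]prop-2-yn-1-one | O=C(C#Cc1cc(OCOC)c(OCOC)cc1OCOC)c1c(O)c(CC=C(C)C)c(OC)c(CC=C(C)C)c1O[Si](C(C)C)(C(C)C)C(C)C
F10 | step 11 | 7-methoxy-6,8-bis(3-methylbut-2-enyl)-5-(triisopropylsilyloxy)-2-[2,4,5-tris(methoxymethoxy)phenyl]chromen-4-one | COc1c(CC=C(C)C)c(O[Si](C(C)C)(C(C)C)C(C)C)c2c(=O)cc(-c3cc(OCOC)c(OCOC)cc3OCOC)oc2c1CC=C(C)C
F11 | step 11 | 7-methoxy-3,6,8-tris(3-methylbut-2-enyl)-5-(triisopropylsilyloxy)-2-[2,4,5-tris(methoxymethoxy)phenyl]chromen-4-one | COc1c(CC=C(C)C)c(O[Si](C(C)C)(C(C)C)C(C)C)c2c(=O)c(CC=C(C)C)c(-c3cc(OCOC)c(OCOC)cc3OCOC)oc2c1CC=C(C)C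
F12 | step 12 | 2,4,5-tris(tert-butyldimethylsilyloxy)benzaldehyde | O=Cc1cc(O[Si](C)(C)C(C)(C)C)c(O[Si](C)(C)C(C)(C)C)cc1O[Si](C)(C)C(C)(C)C
F13 | step 12 | 1-(2,2-dibromoethenyl)-2,4,5-tris(tert-butyldimethylsilyloxy)benzene | BrC(Br)=Cc1cc(O[Si](C)(C)C(C)(C)C)c(O[Si](C)(C)C(C)(C)C)cc1O[Si](C)(C)C(C)(C)C
F14 | step 12 | 1,2,4-tris(tert-butyldimethylsilyloxy)-5-(5-methylhex-4-en-1-ynyl)benzene | CC(C)=CCC#Cc1cc(O[Si](C)(C)C(C)(C)C)c(O[Si](C)(C)C(C)(C)C)cc1O[Si](C)(C)C(C)(C)C
F15 | step 12 | 5-hydroxy-7-methoxy-3,6,8-tris(3-methylbut-2-enyl)-2-[2,4,5-tris(tert-butyldimethylsilyloxy)phenyl]chromen-4-one | COc1c(CC=C(C)C)c(O)c2c(=O)c(CC=C(C)C)c(-c3cc(O[Si](C)(C)C(C)(C)C)c(O[Si](C)(C)C(C)(C)C)cc3O[Si](C)(C)C(C)(C)C)oc2c1CC=C(C)C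
A1 | alternative 1 | 2-bromo-4,5-bis(methoxymethoxy)phenyl 2-[7-methoxy-5-(methoxymethoxy)-6,8-bis(3-methylbut-2-enyl)-4-oxochromen-3-yl]acetate | COc1c(CC=C(C)C)c(OCOC)c2c(=O)c(CC(=O)Oc3cc(OCOC)c(OCOC)cc3Br)coc2c1CC=C(C)C
A2 | alternative 1 | seven-membered lactone of 2-[2-[2-hydroxy-4,5-bis(methoxymethoxy)phenyl]-7-methoxy-5-(methoxymethoxy)-6,8-bis(3-methylbut-2-enyl)-4-oxochromen-3-yl]acetic acid | COc1c(CC=C(C)C)c(OCOC)c2c(=O)c3CC(=O)Oc4cc(OCOC)c(OCOC)cc4-c3oc2c1CC=C(C)C
A3 | alternative 2 | 5-hydroxy-7-methoxy-3,6,8-tris(prop-2-enyl)-2-[2,4,5-tris(methoxymethoxy)phenyl]chromen-4-one | COc1c(CC=C)c(O)c2c(=O)c(CC=C)c(-c3cc(OCOC)c(OCOC)cc3OCOC)oc2c1CC=C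
A4 | alternative 2 | 5-hydroxy-7-methoxy-3,6,8-tris(3-methylbut-2-enyl)-2-[2,4,5-tris(methoxymethoxy)phenyl]chromen-4-one | COc1c(CC=C(C)C)c(O)c2c(=O)c(CC=C(C)C)c(-c3cc(OCOC)c(OCOC)cc3OCOC)oc2c1CC=C(C)C
A5 | alternative 3 | 2-ethynyl-7-methoxy-5-(methoxymethoxy)-3,6,8-tris(3-methylbut-2-enyl)chromen-4-one | COc1c(CC=C(C)C)c(OCOC)c2c(=O)c(CC=C(C)C)c(C#C)oc2c1CC=C(C)C
A6 | alternative 3 | pentacarbonyl[(1-ethoxyethenyl)(methoxy)methylidene]chromium, (CO)5Cr=C(OMe)C(OEt)=CH2 | C=C(OCC)C(OC)=[Cr](=C=O)(=C=O)(=C=O)(=C=O)=C=O
A7 | alternative 3 | 2-(4-ethoxy-2-hydroxy-5-methoxyphenyl)-7-methoxy-5-(methoxymethoxy)-3,6,8-tris(3-methylbut-2-enyl)chromen-4-one | COc1c(CC=C(C)C)c(OCOC)c2c(=O)c(CC=C(C)C)c(-c3cc(OC)c(OCC)cc3O)oc2c1CC=C(C)C
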